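**Plan**

- Numbering: six-membered ring C1 (C=O), C2 (bears the side chain), C3 (enol C–OH), C4 (OMe), C5, C6; cyclopentene C1′ (C–OH), C2′ (CH), C3′ (dienyl), C4′, C5′.
- Cuts: O–CH3 and C1–C2 first, then C2–C3 (alkylzinc + acid chloride), C3′–C(Me)= (Negishi), C2′–CH2 ([3,3]) and C1′–CH3. The enabling feature is that the C4 oxygen stands 1,4 to the C1 carbonyl carbon through C5–C6, so O–C4–C5–C6–C1 can be closed as a γ-butyrolactone that carries the C3 acyl group on C4.
- Forward: the cyclopentene is bought as a 4-silyloxycyclopentenone and edited, the Z-dienyl arm is coupled on, and the acyl lactone is attached. The six-membered ring arises last by one-atom ring expansion of the lactone (acyl transfer from O to C2); the expelled C4 alkoxide is methylated in the same flask.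
- Stereochemistry: C4 comes from (S)-5-oxooxolane-2-carboxylic acid (its C–O bond is never broken). C1′ is set by MeLi addition anti to a silyloxy relay centre that is then oxidised away. C2′ is set by suprafacial [3,3] transfer from a CBS-set carbinol. The Z alkene comes from trans-hydroalumination/iodination and stereoretentive coupling.

Key step: step 16

Remark: the 2-alkyl-1,3-dione is drawn as the enol tautomer of the target SMILES; the two enol forms interconvert, so the carbonyl next to C4 and the one next to C6 are not distinguished in the synthesis.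

**Route**

Step 1
Reactants: 1 but-2-yn-1-ol
Product: 3 (2Z)-3-iodobut-2-en-1-ol, via cyclic alkenylaluminate 2 (not isolated)
Conditions: Red-Al, Et2O, 0 °C → rt; EtOAc; then I2, THF, −78 → 0 °C
Reagents that add atoms: iodine, II
Why: hydroxyl-directed trans-hydroalumination of the propargylic alcohol places aluminium on C3 cis to the CH2O arm in a five-membered aluminate, and iodinolysis of the C–Al bond with retention should give only the Z iodide.

Step 2
Reactants: 3 (2Z)-3-iodobut-2-en-1-ol
Product: 4 (2Z)-1-bromo-3-iodobut-2-ene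
Conditions: PBr3 (0.4 equiv), Et2O, 0 °C
Reagents that add atoms: phosphorus tribromide, BrP(Br)Br
Why: SN2 displacement of the activated primary allylic alcohol by bromide; the alkene geometry is not touched.

Step 3
Reactants: 4 (2Z)-1-bromo-3-iodobut-2-ene; 5 (2-methylprop-1-en-1-yl)magnesium bromide
Product: 6 (2Z)-2-iodo-6-methylhepta-2,5-diene
Conditions: CuI (5 mol%), THF, −30 → 0 °C
Reagents that add atoms: none
Why: copper-catalysed Grignard–allyl bromide coupling at the primary carbon (SN2); attack at the iodine-bearing γ-carbon is blocked and the alkenyl iodide should be inert at this temperature.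

Step 4
Reactants: 7 (4R)-4-[(tert-butyldimethylsilyl)oxy]cyclopent-2-en-1-one
Product: 8 (1S,4R)-4-[(tert-butyldimethylsilyl)oxy]-1-methylcyclopent-2-en-1-ol
Conditions: MeLi, Et2O, −78 °C; then H2O
Reagents that add atoms: methyllithium, [Li]C
Why: substrate-controlled 1,2-addition to the enone carbonyl from the face anti to the C4 silyloxy group sets the tertiary carbinol (OH cis to OTBS); any minor diastereomer can be removed here, before the relay centre is erased.

Step 5
Reactants: 8 (1S,4R)-4-[(tert-butyldimethylsilyl)oxy]-1-methylcyclopent-2-en-1-ol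
Product: 9 (1S,4R)-1-methylcyclopent-2-ene-1,4-diol
Conditions: TBAF, THF, 0 °C → rt
Reagents that add atoms: none
Why: fluoride cleavage of the secondary silyl ether; the acid-sensitive tertiary allylic alcohol is not exposed to acid.

Step 6
Reactants: 9 (1S,4R)-1-methylcyclopent-2-ene-1,4-diol
Product: 10 (4S)-4-hydroxy-4-methylcyclopent-2-en-1-one
Conditions: MnO2, CH2Cl2, rt
Reagents that add atoms: none
Why: allylic oxidation of the secondary alcohol only, under neutral conditions that avoid retro-aldol opening of the β-hydroxy ketone; the relay stereocentre is erased and the tertiary one remains (1,4-chirality relay).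

Step 7
Reactants: 10 (4S)-4-hydroxy-4-methylcyclopent-2-en-1-one
Product: 11 (4S)-4-methyl-4-(triethylsilyloxy)cyclopent-2-en-1-one
Conditions: TESOTf, 2,6-lutidine, CH2Cl2, −78 → 0 °C
Reagents that add atoms: triethylsilyl trifluoromethanesulfonate, CC[Si](CC)(CC)OS(=O)(=O)C(F)(F)F
Why: silylation of the tertiary alcohol with a silyl triflate; it blocks retro-aldol racemisation and protects the carbinol up to the last step.

Step 8
Reactants: 11 (4S)-4-methyl-4-(triethylsilyloxy)cyclopent-2-en-1-one
Product: 13 (4S)-2-bromo-4-methyl-4-(triethylsilyloxy)cyclopent-2-en-1-one, via trans-dibromide 12 (not isolated)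
Conditions: Br2, CH2Cl2, 0 °C; then Et3N, 0 °C → rt
Reagents that add atoms: bromine, BrBr
Why: bromine addition to the enone C=C followed by base-induced loss of HBr (acidic α-H, β-Br) gives the α-bromoenone, which is the handle for the later diene coupling.

Step 9
Reactants: 13 (4S)-2-bromo-4-methyl-4-(triethylsilyloxy)cyclopent-2-en-1-one
Product: 14 (1R,4S)-2-bromo-4-methyl-4-(triethylsilyloxy)cyclopent-2-en-1-ol
Conditions: (S)-Me-CBS (20 mol%), BH3·SMe2, THF, −20 °C; MeOH
Reagents that add atoms: none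
Why: Corey–Bakshi–Shibata reduction; with the α-bromovinyl carbon as the large group the (S)-catalyst should deliver hydride to give the (1R) carbinol, cis to the silyloxy group (reagent control).

Step 10
Reactants: 14 (1R,4S)-2-bromo-4-methyl-4-(triethylsilyloxy)cyclopent-2-en-1-ol; 15 triethyl orthoacetate
Product: 18 ethyl 2-[(1S,5S)-2-bromo-5-methyl-5-(triethylsilyloxy)cyclopent-2-en-1-yl]acetate, via mixed orthoester 16 (not isolated), via ketene acetal 17 (not isolated)
Conditions: EtCO2H (10 mol%), xylene, 140 °C, removal of EtOH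
Reagents that add atoms: none
Why: Johnson–Claisen rearrangement; the [3,3] shift within the ring is necessarily suprafacial, so the carbinol configuration is transferred to C2′ with CH2CO2Et cis to the silyloxy group, and the double bond moves to C3′=C4′ next to bromine.

Step 11
Reactants: 6 (2Z)-2-iodo-6-methylhepta-2,5-diene; 18 ethyl 2-[(1S,5S)-2-bromo-5-methyl-5-(triethylsilyloxy)cyclopent-2-en-1-yl]acetate
Product: 21 ethyl 2-[(1R,5S)-5-methyl-2-[(2Z)-6-methylhepta-2,5-dien-2-yl]-5-(triethylsilyloxy)cyclopent-2-en-1-yl]acetate, via alkenyllithium 19 (not isolated), via alkenylzinc chloride 20 (not isolated)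
Conditions: 6, t-BuLi (2 equiv), Et2O, −78 °C; ZnCl2, THF, −78 °C → rt; then 18, Pd2(dba)3 (2.5 mol%), SPhos (10 mol%), THF, 50 °C
Reagents that add atoms: none
Why: Negishi coupling; iodine–lithium exchange and transmetalation to zinc proceed with retention, and Pd-catalysed sp2–sp2 coupling with the alkenyl bromide retains both alkene geometries, so the Z diene should result while the ester tolerates the organozinc.

Step 12
Reactants: 21 ethyl 2-[(1R,5S)-5-methyl-2-[(2Z)-6-methylhepta-2,5-dien-2-yl]-5-(triethylsilyloxy)cyclopent-2-en-1-yl]acetate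
Product: 22 2-[(1R,5S)-5-methyl-2-[(2Z)-6-methylhepta-2,5-dien-2-yl]-5-(triethylsilyloxy)cyclopent-2-en-1-yl]ethan-1-ol
Conditions: LiAlH4, Et2O, 0 °C; Fieser work-up
Reagents that add atoms: none
Why: hydride reduction of the ester to the primary alcohol; the alkenes and the silyl ether are inert.

Step 13
Reactants: 22 2-[(1R,5S)-5-methyl-2-[(2Z)-6-methylhepta-2,5-dien-2-yl]-5-(triethylsilyloxy)cyclopent-2-en-1-yl]ethan-1-ol
Product: 23 triethyl{[(1S,2R)-2-(2-iodoethyl)-1-methyl-3-[(2Z)-6-methylhepta-2,5-dien-2-yl]cyclopent-3-en-1-yl]oxy}silane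
Conditions: PPh3, I2, imidazole (premixed), CH2Cl2, 0 °C → rt
Reagents that add atoms: iodine, II
Why: Appel-type iodination of the primary alcohol through the alkoxyphosphonium salt; premixing keeps free iodine away from the diene and imidazole buffers the silyl ether.

Step 14
Reactants: 24 (2S)-5-oxooxolane-2-carboxylic acid
Product: 25 (2S)-5-oxooxolane-2-carbonyl chloride
Conditions: (COCl)2, DMF (cat.), CH2Cl2, 0 °C → rt
Reagents that add atoms: oxalyl chloride, ClC(=O)C(=O)Cl
Why: acid chloride formation under base-free Vilsmeier catalysis, which gives no route to a ketene and so should keep the α-stereocentre intact.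

Step 15
Reactants: 23 triethyl{[(1S,2R)-2-(2-iodoethyl)-1-methyl-3-[(2Z)-6-methylhepta-2,5-dien-2-yl]cyclopent-3-en-1-yl]oxy}silane; 25 (2S)-5-oxooxolane-2-carbonyl chloride
Product: 27 (5S)-5-{3-[(1R,5S)-5-methyl-2-[(2Z)-6-methylhepta-2,5-dien-2-yl]-5-(triethylsilyloxy)cyclopent-2-en-1-yl]propanoyl}oxolan-2-one, via alkylzinc iodide 26 (not isolated)
Conditions: Zn dust (activated, BrCH2CH2Br/TMSCl cat.), THF, 40 °C; then 25, Pd(PPh3)4 (5 mol%), THF, 0 °C → rt
Reagents that add atoms: none
Why: zinc insertion into the primary C–I bond and Pd-catalysed Negishi acylation by the acid chloride; the alkylzinc should not add to the lactone or to the ketone formed, so the acyl lactone is obtained without over-addition.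

Step 16
Reactants: 27 (5S)-5-{3-[(1R,5S)-5-methyl-2-[(2Z)-6-methylhepta-2,5-dien-2-yl]-5-(triethylsilyloxy)cyclopent-2-en-1-yl]propanoyl}oxolan-2-one
Product: 30 (4S)-3-hydroxy-4-methoxy-2-{[(1R,5S)-5-methyl-2-[(2Z)-6-methylhepta-2,5-dien-2-yl]-5-(triethylsilyloxy)cyclopent-2-en-1-yl]methyl}cyclohex-2-en-1-one, via lithium enolate 28 (not isolated), via dilithium hydroxy-dionate 29 (not isolated)
Conditions: 27 added to LiHMDS (2.1 equiv), THF, −78 → 0 °C; then MeOTf (1.1 equiv), −78 → −20 °C; dil. aq. HCl to pH 4, 0 °C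
Reagents that add atoms: methyl trifluoromethanesulfonate, COS(=O)(=O)C(F)(F)F
Why: LiHMDS removes a proton from C2 (the ketone CH2 remote from the oxygen-bearing methine) and the enolate carbon adds to the lactone carbonyl C1 in a 6-(enolexo)-exo-trig closure; collapse of the tetrahedral intermediate breaks the acyl C1–O bond, so the five-membered lactone (O, C1, C6, C5, C4) becomes the six-membered carbocycle C1–C6 and the ring oxygen is left as the C4 alkoxide. The closest known reaction type is the base-mediated intramolecular Claisen condensation of δ-keto esters to cyclohexane-1,3-diones, here with the ester tied back as a γ-lactone. No stereocentre is made: C4 is the lactone carbon of 24 and its C–O and C–H bonds are never broken, so the (S) configuration should be carried over with retention. The step needs regioselective enolisation, which the bulky amide at −78 °C with inverse addition should secure because the other ketone α-proton sits on a tertiary, oxygen-substituted ring carbon and the lactone α-protons are less acidic than those of the ketone. C- versus O-acylation is not critical, since only C-acylation ends in the stabilised diketonate and an O-acylated enol lactone would be reopened by the alkoxide. In the quench the alkoxide of dianion 29 is the more basic and harder site and should take up the one equivalent of MeOTf in preference to the delocalised diketonate.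

Step 17
Reactants: 30 (4S)-3-hydroxy-4-methoxy-2-{[(1R,5S)-5-methyl-2-[(2Z)-6-methylhepta-2,5-dien-2-yl]-5-(triethylsilyloxy)cyclopent-2-en-1-yl]methyl}cyclohex-2-en-1-one
Product: 31 (4S)-3-hydroxy-2-{[(1R,5S)-5-hydroxy-5-methyl-2-[(2Z)-6-methylhepta-2,5-dien-2-yl]cyclopent-2-en-1-yl]methyl}-4-methoxycyclohex-2-en-1-one (CNP0148956.1)
Conditions: HF·pyridine, pyridine, THF, 0 °C → rt
Reagents that add atoms: none
Why: buffered fluoride cleavage of the tertiary triethylsilyl ether; it leaves the vinylogous acid, the methyl ether and the diene untouched and avoids acid-promoted cyclodehydration between the tertiary alcohol and the dione.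

**Compound list**

1 | but-2-yn-1-ol | CC#CCO | starting material
2 | sodium 2,2-bis(2-methoxyethoxy)-3-methyl-2,5-dihydro-1,2-oxaluminol-2-uide (cyclic alkenylaluminate) | [Na+].C/C1=C/CO[Al-]1(OCCOC)OCCOC | intermediate
3 | (2Z)-3-iodobut-2-en-1-ol | I/C(C)=C\CO | intermediate
4 | (2Z)-1-bromo-3-iodobut-2-ene | I/C(C)=C\CBr | intermediate
5 | (2-methylprop-1-en-1-yl)magnesium bromide | CC(C)=C[Mg]Br | starting material
6 | (2Z)-2-iodo-6-methylhepta-2,5-diene | I/C(C)=C\CC=C(C)C | intermediate
7 | (4R)-4-[(tert-butyldimethylsilyl)oxy]cyclopent-2-en-1-one | CC(C)(C)[Si](C)(C)O[C@H]1C=CC(=O)C1 | starting material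
8 | (1S,4R)-4-[(tert-butyldimethylsilyl)oxy]-1-methylcyclopent-2-en-1-ol | CC(C)(C)[Si](C)(C)O[C@H]1C=C[C@@](C)(O)C1 | intermediate
9 | (1S,4R)-1-methylcyclopent-2-ene-1,4-diol | O[C@H]1C=C[C@@](C)(O)C1 | intermediate
10 | (4S)-4-hydroxy-4-methylcyclopent-2-en-1-one | O=C1C=C[C@@](C)(O)C1 | intermediate
11 | (4S)-4-methyl-4-(triethylsilyloxy)cyclopent-2-en-1-one | O=C1C=C[C@@](C)(O[Si](CC)(CC)CC)C1 | intermediate
12 | (4S)-2,3-dibromo-4-methyl-4-(triethylsilyloxy)cyclopentan-1-one (trans-dibromide, C2/C3 not defined) | O=C1C(Br)C(Br)[C@@](C)(O[Si](CC)(CC)CC)C1 | intermediate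
13 | (4S)-2-bromo-4-methyl-4-(triethylsilyloxy)cyclopent-2-en-1-one | O=C1C(Br)=C[C@@](C)(O[Si](CC)(CC)CC)C1 | intermediate
14 | (1R,4S)-2-bromo-4-methyl-4-(triethylsilyloxy)cyclopent-2-en-1-ol | O[C@H]1C(Br)=C[C@@](C)(O[Si](CC)(CC)CC)C1 | intermediate
15 | triethyl orthoacetate (1,1,1-triethoxyethane) | CC(OCC)(OCC)OCC | starting material
16 | (1R,4S)-2-bromo-1-(1,1-diethoxyethoxy)-4-methyl-4-(triethylsilyloxy)cyclopent-2-ene (mixed orthoester) | CCOC(C)(OCC)O[C@H]1C(Br)=C[C@@](C)(O[Si](CC)(CC)CC)C1 | intermediate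
17 | (1R,4S)-2-bromo-1-[(1-ethoxyethenyl)oxy]-4-methyl-4-(triethylsilyloxy)cyclopent-2-ene (ketene acetal) | C=C(OCC)O[C@H]1C(Br)=C[C@@](C)(O[Si](CC)(CC)CC)C1 | intermediate
18 | ethyl 2-[(1S,5S)-2-bromo-5-methyl-5-(triethylsilyloxy)cyclopent-2-en-1-yl]acetate | CCOC(=O)C[C@@H]1C(Br)=CC[C@]1(C)O[Si](CC)(CC)CC | intermediate
19 | [(2E)-6-methylhepta-2,5-dien-2-yl]lithium (Li cis to C4; geometry of 6 retained) | [Li]/C(C)=C\CC=C(C)C | intermediate
20 | chloro[(2Z)-6-methylhepta-2,5-dien-2-yl]zinc | Cl[Zn]/C(C)=C\CC=C(C)C | intermediate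
21 | ethyl 2-[(1R,5S)-5-methyl-2-[(2Z)-6-methylhepta-2,5-dien-2-yl]-5-(triethylsilyloxy)cyclopent-2-en-1-yl]acetate | CCOC(=O)C[C@@H]1C(/C(C)=C\CC=C(C)C)=CC[C@]1(C)O[Si](CC)(CC)CC | intermediate
22 | 2-[(1R,5S)-5-methyl-2-[(2Z)-6-methylhepta-2,5-dien-2-yl]-5-(triethylsilyloxy)cyclopent-2-en-1-yl]ethan-1-ol | OCC[C@@H]1C(/C(C)=C\CC=C(C)C)=CC[C@]1(C)O[Si](CC)(CC)CC | intermediate
23 | triethyl{[(1S,2R)-2-(2-iodoethyl)-1-methyl-3-[(2Z)-6-methylhepta-2,5-dien-2-yl]cyclopent-3-en-1-yl]oxy}silane | ICC[C@@H]1C(/C(C)=C\CC=C(C)C)=CC[C@]1(C)O[Si](CC)(CC)CC | intermediate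
24 | (2S)-5-oxooxolane-2-carboxylic acid | OC(=O)[C@@H]1CCC(=O)O1 | starting material
25 | (2S)-5-oxooxolane-2-carbonyl chloride | ClC(=O)[C@@H]1CCC(=O)O1 | intermediate
26 | iodo{2-[(1R,5S)-5-methyl-2-[(2Z)-6-methylhepta-2,5-dien-2-yl]-5-(triethylsilyloxy)cyclopent-2-en-1-yl]ethyl}zinc | I[Zn]CC[C@@H]1C(/C(C)=C\CC=C(C)C)=CC[C@]1(C)O[Si](CC)(CC)CC | intermediate
27 | (5S)-5-{3-[(1R,5S)-5-methyl-2-[(2Z)-6-methylhepta-2,5-dien-2-yl]-5-(triethylsilyloxy)cyclopent-2-en-1-yl]propanoyl}oxolan-2-one | O=C(CC[C@@H]1C(/C(C)=C\CC=C(C)C)=CC[C@]1(C)O[Si](CC)(CC)CC)[C@@H]2CCC(=O)O2 | intermediate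
28 | lithium (Z)-enolate of 27 (enolised toward C2) | [Li]O/C(=C\C[C@@H]1C(/C(C)=C\CC=C(C)C)=CC[C@]1(C)O[Si](CC)(CC)CC)[C@@H]2CCC(=O)O2 | intermediate
29 | dilithium salt of (4S)-3,4-dihydroxy-2-{[(1R,5S)-5-methyl-2-[(2Z)-6-methylhepta-2,5-dien-2-yl]-5-(triethylsilyloxy)cyclopent-2-en-1-yl]methyl}cyclohex-2-en-1-one | [Li+].[Li+].[O-][C@H]1CCC(=O)C(C[C@@H]2C(/C(C)=C\CC=C(C)C)=CC[C@]2(C)O[Si](CC)(CC)CC)=C1[O-] | intermediate
30 | (4S)-3-hydroxy-4-methoxy-2-{[(1R,5S)-5-methyl-2-[(2Z)-6-methylhepta-2,5-dien-2-yl]-5-(triethylsilyloxy)cyclopent-2-en-1-yl]methyl}cyclohex-2-en-1-one | CO[C@H]1CCC(=O)C(C[C@@H]2C(/C(C)=C\CC=C(C)C)=CC[C@]2(C)O[Si](CC)(CC)CC)=C1O | intermediate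
31 | (4S)-3-hydroxy-2-{[(1R,5S)-5-hydroxy-5-methyl-2-[(2Z)-6-methylhepta-2,5-dien-2-yl]cyclopent-2-en-1-yl]methyl}-4-methoxycyclohex-2-en-1-one (CNP0148956.1) | CO[C@H]1CCC(=O)C(C[C@@H]2C(/C(C)=C\CC=C(C)C)=CC[C@]2(C)O)=C1O | target

**Totals**

Total step count: 17. Longest linear sequence: 13 steps (steps 4–13, 15, 16, 17, from compound 7).

**Steps most likely to fail**

1. Step 16. The one-flask quench may not discriminate cleanly between the C4 alkoxide and the diketonate, so methylation could also occur at the enolate oxygen or at C2. Proton transfer to the enolate on the side of the oxygen-bearing methine could erode C4. Fallback, setting out from 27 and returning at 30: the ring expansion is run alone (LiHMDS, THF, −78 → 0 °C, acidic work-up) and the neutral (4S)-3,4-dihydroxy-2-(cyclopentenylmethyl)cyclohex-2-en-1-one F1 is isolated. Exhaustive O-methylation with Me3OBF4 and proton sponge in CH2Cl2 then caps the C4 hydroxyl and the enol together, which should give the regioisomeric vinylogous esters (4S)-3,4-dimethoxy enone F2 and (6S)-3,6-dimethoxy enone F3. Both should converge on 30 when the enol ether alone is hydrolysed with aqueous LiOH in THF and the mixture is acidified.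

2. Step 10. The [3,3] shift has to form a bond at a carbon flanked by the quaternary silyloxy centre and may be slow, so acid-promoted ionisation or elimination of the allylic orthoester, or loss of the silyl ether, could compete at 140 °C. Fallback, setting out from 14 and returning at 18: the alcohol is acetylated (Ac2O, pyridine, DMAP) to (1R,4S)-2-bromo-4-methyl-4-(triethylsilyloxy)cyclopent-2-en-1-yl acetate F4. Enolisation with LDA in the presence of TMSCl/Et3N at −78 °C gives the trimethylsilyl ketene acetal F5, which should undergo Ireland–Claisen rearrangement on warming to room temperature under base, without acid. Work-up gives 2-[(1S,5S)-2-bromo-5-methyl-5-(triethylsilyloxy)cyclopent-2-en-1-yl]acetic acid F6, and esterification with EtI/K2CO3 in DMF returns 18.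

3. Step 11. Oxidative addition and transmetalation at the hindered alkenyl bromide may be slow, leaving time for homocoupling and for Z-to-E isomerisation of the alkenylzinc. Fallback, setting out from 11 and returning at 21: the coupling is moved to the flat enone stage. Iodine and pyridine convert 11 into (4S)-2-iodo-4-methyl-4-(triethylsilyloxy)cyclopent-2-en-1-one F7. Negishi coupling of this α-iodoenone with 20 (Pd catalyst, THF, rt) should give (4S)-4-methyl-2-[(2Z)-6-methylhepta-2,5-dien-2-yl]-4-(triethylsilyloxy)cyclopent-2-en-1-one F8. (S)-CBS reduction then gives (1R,4S)-4-methyl-2-[(2Z)-6-methylhepta-2,5-dien-2-yl]-4-(triethylsilyloxy)cyclopent-2-en-1-ol F9, and Johnson–Claisen rearrangement of this alcohol with 15 leads to 21.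

**Further compounds**

F1 | step 16 | (4S)-3,4-dihydroxy-2-{[(1R,5S)-5-methyl-2-[(2Z)-6-methylhepta-2,5-dien-2-yl]-5-(triethylsilyloxy)cyclopent-2-en-1-yl]methyl}cyclohex-2-en-1-one | O[C@H]1CCC(=O)C(C[C@@H]2C(/C(C)=C\CC=C(C)C)=CC[C@]2(C)O[Si](CC)(CC)CC)=C1O
F2 | step 16 | (4S)-3,4-dimethoxy-2-{[(1R,5S)-5-methyl-2-[(2Z)-6-methylhepta-2,5-dien-2-yl]-5-(triethylsilyloxy)cyclopent-2-en-1-yl]methyl}cyclohex-2-en-1-one | CO[C@H]1CCC(=O)C(C[C@@H]2C(/C(C)=C\CC=C(C)C)=CC[C@]2(C)O[Si](CC)(CC)CC)=C1OC
F3 | step 16 | (6S)-3,6-dimethoxy-2-{[(1R,5S)-5-methyl-2-[(2Z)-6-methylhepta-2,5-dien-2-yl]-5-(triethylsilyloxy)cyclopent-2-en-1-yl]methyl}cyclohex-2-en-1-one | CO[C@H]1CCC(OC)=C(C[C@@H]2C(/C(C)=C\CC=C(C)C)=CC[C@]2(C)O[Si](CC)(CC)CC)C1=O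
F4 | step 10 | (1R,4S)-2-bromo-4-methyl-4-(triethylsilyloxy)cyclopent-2-en-1-yl acetate | CC(=O)O[C@H]1C(Br)=C[C@@](C)(O[Si](CC)(CC)CC)C1
F5 | step 10 | (1R,4S)-2-bromo-4-methyl-4-(triethylsilyloxy)-1-{[1-(trimethylsilyloxy)ethenyl]oxy}cyclopent-2-ene | C=C(O[Si](C)(C)C)O[C@H]1C(Br)=C[C@@](C)(O[Si](CC)(CC)CC)C1
F6 | step 10 | 2-[(1S,5S)-2-bromo-5-methyl-5-(triethylsilyloxy)cyclopent-2-en-1-yl]acetic acid | OC(=O)C[C@@H]1C(Br)=CC[C@]1(C)O[Si](CC)(CC)CC
F7 | step 11 | (4S)-2-iodo-4-methyl-4-(triethylsilyloxy)cyclopent-2-en-1-one | O=C1C(I)=C[C@@](C)(O[Si](CC)(CC)CC)C1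
F8 | step 11 | (4S)-4-methyl-2-[(2Z)-6-methylhepta-2,5-dien-2-yl]-4-(triethylsilyloxy)cyclopent-2-en-1-one | O=C1C(/C(C)=C\CC=C(C)C)=C[C@@](C)(O[Si](CC)(CC)CC)C1
F9 | step 11 | (1R,4S)-4-methyl-2-[(2Z)-6-methylhepta-2,5-dien-2-yl]-4-(triethylsilyloxy)cyclopent-2-en-1-ol | O[C@H]1C(/C(C)=C\CC=C(C)C)=C[C@@](C)(O[Si](CC)(CC)CC)C1
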